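**Remark on the chemistry (assumption):** the lactol carbon of the target can equilibrate with the open formyl-acid form, so the route frees the (R)-lactol only in the last operation and under neutral, aprotic conditions, and how long the free lactol then holds its configuration is a property of the compound; lower-case locants b1–b6 denote the carbons of ring B.

## Analysis of the target

The target is a tetracyclic depsidone: ring A and ring B are joined by a diaryl ether oxygen and by an aryl ester, which together close a seven-membered dioxepinone, and ring B is also fused to a five-membered lactone whose sp3 carbon is a lactol (a 3-hydroxyphthalide). Ring A carries, in order round the ring, OMe, H, CH3, the ester carbonyl, the ether oxygen and a free OH. Ring B is hexasubstituted, with the ether oxygen at b1, the ester oxygen at b2, a methyl at b3, a free hydroxyl at b4, the lactone carbonyl carbon at b5 and the lactol carbon at b6. The only stereocentre is the lactol carbon, (R), which bears H, OH, the ring oxygen and b6; it has no partner to relate to and can epimerise through ring–chain tautomerism. The sensitive groups are this lactol (acid, base, protic media), the depsidone ester (nucleophiles, base) and the electron-rich phenols (oxidants). The synthesis is hard because the ether is flanked by four ortho substituents, ring B has no C–H left for late functionalisation, and the stereocentre is stable only while masked. The strategy rests on the pattern of ring B: the run b1–b4 (O, O, C-methyl, O) is the oxygenation pattern of a 4-oxy-2-methylacetoacetate (its C4, C3, C2 and C1), and the pair b5/b6, with the lactone carbonyl and the lactol carbon, is C3/C4 of a 2(5H)-furanone whose C5 is the stereocentre.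

## Retrosynthetic reasoning

**25 from 24.** The last cut is at two benzylic O–C bonds: the benzyl ether on the ring A hydroxyl and the acetal bond that ties the lactol oxygen to the carbinol carbon of 15. Both fall in one neutral hydrogenolysis. The acetal is cleaved on the auxiliary side, so the lactol C–O bond is never broken and the free lactol appears only at the very end.

**24 from 23 from 22.** The seven-membered ring is opened at the aryl ester C–O bond, not at the diaryl ether. The ester is the easy link to close: in 23 the ring A acid can reach only the b2 hydroxyl, since b4 is too far. The hard link, the ether, stays in place. The acid is carried as an allyl ester so that it can be freed without acid, base or hydrogen.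

**22 from 12 and 19.** Ring B is cut at b1–b6 and at b4–b5. This puts all four heteroatom-bearing carbons b1–b4 into one four-carbon diene (12) of alternating polarity and the two carbon-substituted positions into a butenolide (19). Three things are gained: the ether oxygen arrives already bonded to ring A, the hexasubstitution pattern is fixed by the two fragments, and the stereocentre arrives finished. The forward reaction must form the two C–C bonds head-to-tail and aromatise without disturbing the acetal.

**19 from 17, 17 from 16, 16 from 14 and 15, 14 from 13.** The bromine on C3 of 19 supplies the oxidation level for aromatisation and comes from bromination–dehydrobromination of 17. Compound 17 is one of the two C5 epimers that make up 16, so the stereocentre is fixed at this cheapest stage by separating two diastereomers, and the unwanted part of 16 can be re-equilibrated with acid. The acetal C–O bond of 16 is cut to give racemic lactol 14 and the chiral alcohol 15, and 14 is the photooxygenation product of 13.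

**12 from 10, 10 from 6 and 9, 9 from 7.** The diene is the bis-silyl enol ether of β-ketoester 10. In 10 the ether C–O bond is cut at the sp3 carbon, so the crowded diaryl ether of the target is formed as a phenoxide alkylation by the primary α-keto bromide 9. Bromide 9 comes from 7 by bromination.

**6 back to 1.** The ring A salicylate 6 needs one free phenol (future ether), one protected phenol (future free OH) and one methyl ether. Disconnection runs through ester 6, acid 5, aldehyde 4 (selective benzylation of the non-chelated hydroxyl), catechol 3 (chelation-controlled double demethylation), aldehyde 2 and arene 1, in which the three oxygens and the methyl are already in place.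

## Alternatives that were turned down

Alternative 1: The bond between b5 and the lactone carbonyl carbon is cut. In the forward key step the bromo aldehyde A2, a complete bis-benzyl-protected depsidone with Br at b5 and CHO at b6, is hydroxycarbonylated with Pd(OAc)2, Xantphos, carbon monoxide and water, and the carboxyl group so formed closes on the neighbouring aldehyde to give lactol A1. In its favour, the key step belongs to a well-charted reaction class, the carboxyl carbon arrives last, and no moisture-sensitive diene is needed; on reliability of the key bond formation it is stronger than the chosen route. Against it, the lactol forms by spontaneous closure of an achiral aldehyde acid, so A1 is racemic by construction and a late resolution would have to be added. A2 also requires six positions of ring B to be functionalised one by one and an ether coupling between two doubly ortho-substituted arenes, the bromide lies between two substituted carbons, and aqueous base with heat endangers the depsidone ester. In exchange for an untested annulation, the chosen route offers a stereocentre brought in pure, an ether made by substitution at an sp3 carbon, and ring B made in one step.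

Alternative 2: The diaryl ether C–O bond on ring A is cut, which leads back to depside A4. In the forward key step PhI(OAc)2 in a fluoroalcohol oxidises the ring A phenol of A4, and the ring B phenol adds to the free ortho carbon to give depsidone A3 after rearomatisation. In its favour, it is the shortest route, the depside ester is trivial to make, and the ring A hydroxyl emerges unprotected; on step economy it is clearly stronger. Against it, the oxidised ring A phenol has three reactive positions: besides the wanted ortho CH there are the methoxy-bearing ortho carbon and the methyl-bearing para carbon, which such oxidations commonly attack with dearomatisation. Ring B, with its own free phenol, can also be oxidised, and A3 carries an aldehyde and an ester, so the lactol would again close without stereocontrol. The chosen route is longer but fixes the regiochemistry of both rings by construction and controls the stereocentre.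

Alternative 3: The ring B bond between the ester-bearing carbon and the lactol-bearing carbon is cut, which gives the open-chain trioxo ester A6. In the forward key step mild base folds A6 by aldol addition, dehydration and enolisation into arene A5. In its favour, it also builds ring B de novo with every substituent in place, and polyketide-type folding is sound in principle. Against it, A6 is a long, fragile chain that can close in several modes (other aldol and Claisen pairings, pyrone formation), and after A5 the diaryl ether must still be made on a hindered phenol between two fully substituted rings, while the masked aldehyde again gives a racemic lactol. The chosen route uses the same idea of a ring B built from acyclic carbon, but brings the ether oxygen in on the diene and the stereocentre in on the dienophile.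

Key step: step 13

## Route

Step 1
Reactants: 1 3,4,5-trimethoxytoluene
Product: 2 2,3,4-trimethoxy-6-methylbenzaldehyde
Conditions: POCl3, DMF, 0 → 80 °C; aq. NaOAc
Reagents that add atoms: N,N-dimethylformamide (CN(C)C=O); water (O)
Why: Vilsmeier–Haack formylation; the two free ring positions are equivalent and activated by the methoxy groups, so one aldehyde should form.

Step 2
Reactants: 2 2,3,4-trimethoxy-6-methylbenzaldehyde
Product: 3 2,3-dihydroxy-4-methoxy-6-methylbenzaldehyde
Conditions: BCl3 (2.5 equiv), CH2Cl2, 0 °C → rt; H2O
Reagents that add atoms: none
Why: Chelation-controlled Lewis acid ether cleavage: boron bound to the aldehyde oxygen removes the ortho methyl, the aryloxyboron chloride so formed bridges to the next methoxy oxygen and removes that methyl as well, and the para methoxy group, which has no such assistance, should survive.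

Step 3
Reactants: 3 2,3-dihydroxy-4-methoxy-6-methylbenzaldehyde
Product: 4 3-(benzyloxy)-2-hydroxy-4-methoxy-6-methylbenzaldehyde
Conditions: NaH (2.2 equiv), DMF, 0 °C; BnBr (1.0 equiv), 0 °C → rt
Reagents that add atoms: benzyl bromide (BrCc1ccccc1)
Why: Williamson etherification of the dianion; the C2 oxide is chelated to the aldehyde and conjugated with it, so the C3 oxide is the more nucleophilic and should be alkylated first.

Step 4
Reactants: 4 3-(benzyloxy)-2-hydroxy-4-methoxy-6-methylbenzaldehyde
Product: 5 3-(benzyloxy)-2-hydroxy-4-methoxy-6-methylbenzoic acid
Conditions: NaClO2, NaH2PO4, 2-methyl-2-butene (excess), t-BuOH–THF–H2O, 0 °C → rt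
Reagents that add atoms: sodium chlorite ([Na+].[O-]Cl=O)
Why: Pinnick oxidation; the alkene in excess traps hypochlorous acid before it can chlorinate the one free, activated ring position.

Step 5
Reactants: 5 3-(benzyloxy)-2-hydroxy-4-methoxy-6-methylbenzoic acid
Product: 6 allyl 3-(benzyloxy)-2-hydroxy-4-methoxy-6-methylbenzoate
Conditions: allyl bromide, KHCO3, DMF, rt
Reagents that add atoms: allyl bromide (C=CCBr)
Why: Carboxylate O-alkylation; bicarbonate ionises the acid but not the hydrogen-bonded phenol, so only the ester should form.

Step 6
Reactants: 7 methyl 2-methyl-3-oxobutanoate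
Product: 9 methyl 4-bromo-2-methyl-3-oxobutanoate, via methyl 2-bromo-2-methyl-3-oxobutanoate 8 (not isolated)
Conditions: Br2 (1.0 equiv), CHCl3, 0 °C → rt, 16 h
Reagents that add atoms: bromine (BrBr)
Why: Electrophilic α-bromination gives the tertiary bromide 8 first, and the HBr formed equilibrates it to the terminal bromide 9, the usual course for 2-alkylacetoacetates.

Step 7
Reactants: 6 allyl 3-(benzyloxy)-2-hydroxy-4-methoxy-6-methylbenzoate; 9 methyl 4-bromo-2-methyl-3-oxobutanoate
Product: 10 methyl 4-{2-[(allyloxy)carbonyl]-6-(benzyloxy)-5-methoxy-3-methylphenoxy}-2-methyl-3-oxobutanoate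
Conditions: NaH (2.1 equiv), THF–DMF, 0 → 40 °C; aq. NH4Cl
Reagents that add atoms: none
Why: Williamson etherification at the primary α-keto carbon with the ketoester held as its sodium enolate, the standard way to 4-alkoxy- and 4-aryloxyacetoacetates; the enolate prevents self-condensation of 9 and keeps the ArOCH2 carbon from being deprotonated and attacking the neighbouring ester.

Step 8
Reactants: 10 methyl 4-{2-[(allyloxy)carbonyl]-6-(benzyloxy)-5-methoxy-3-methylphenoxy}-2-methyl-3-oxobutanoate
Product: 12 allyl 3-(benzyloxy)-4-methoxy-2-{[(1Z,3Z)-4-methoxy-3-methyl-2,4-bis(trimethylsilyloxy)buta-1,3-dien-1-yl]oxy}-6-methylbenzoate, via silyl enol ether 11 (not isolated)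
Conditions: Me3SiOSO2CF3 (2.3 equiv), Et3N (3 equiv), Et2O, 0 °C → rt; pentane extraction under argon, used crude
Reagents that add atoms: trimethylsilyl trifluoromethanesulfonate (C[Si](C)(C)OS(=O)(=O)C(F)(F)F)
Why: Soft enolisation twice: the ketone is silylated toward the methyl-bearing carbon to give 11, then O-silylation of the ester and removal of a proton from the ArOCH2 carbon (the only acidic position left, activated by the aryloxy group) give the ketene acetal; no amide base is used, which avoids deprotonation of the ring A methyl and Claisen attack on the ortho ester, and the aryloxy group is expected to lie trans to the methyl-bearing carbon (1Z in the dienyl name), outside the s-cis diene.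

Step 9
Reactants: 13 furfural
Product: 14 5-hydroxyfuran-2(5H)-one
Conditions: O2, rose bengal (C20H2Cl4I4Na2O5, cat.), hν (visible), MeOH, rt
Reagents that add atoms: dioxygen (O=O)
Why: Singlet-oxygen [4+2] addition to the furan gives an endoperoxide that methanol fragments with loss of the formyl carbon; the lactol is racemic and no stereocentre is fixed yet.

Step 10
Reactants: 14 5-hydroxyfuran-2(5H)-one; 15 (S)-1-phenylethanol
Product: 16 5-[(1S)-1-phenylethoxy]furan-2(5H)-one as the pair of C5 epimers
Conditions: PPTS (cat.), benzene, reflux, Dean–Stark trap
Reagents that add atoms: none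
Why: Acid-catalysed acetalisation of the pseudo-acid with azeotropic removal of water; the alcohol oxygen attacks the cyclic oxocarbenium ion, so the carbinol centre of 15 is retained, while the acetal carbon forms without control and 16 is expected as both C5 epimers.

Step 11
Reactants: 16 5-[(1S)-1-phenylethoxy]furan-2(5H)-one as the pair of C5 epimers
Product: 17 (5R)-5-[(1S)-1-phenylethoxy]furan-2(5H)-one
Conditions: SiO2 chromatography or fractional crystallisation; the (5S)-rich fraction is returned to PPTS (cat.), benzene, reflux and separated again
Reagents that add atoms: none
Why: Resolution by diastereomer separation with recycling: the (S)-phenylethyl group makes the two C5 epimers of 16 diastereomers with different physical properties, and the unwanted (5S) component is brought back to the epimer mixture by acid-catalysed epimerisation of the acetal carbon through the cyclic oxocarbenium ion, so the (5R) configuration of 17 is secured here by separation and not by a selective bond formation.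

Step 12
Reactants: 17 (5R)-5-[(1S)-1-phenylethoxy]furan-2(5H)-one
Product: 19 (5R)-3-bromo-5-[(1S)-1-phenylethoxy]furan-2(5H)-one, via dibromide 18 (not isolated)
Conditions: Br2 (1.05 equiv), CH2Cl2, 0 °C → rt, dark; then Et3N (1.2 equiv), 0 °C
Reagents that add atoms: bromine (BrBr)
Why: Anti addition of bromine to the enoate, then E1cB loss of HBr (acidic α-hydrogen removed, β-bromide expelled) leaves bromine on C3; no bond at C5 is touched and the base contact is short and cold, so (5R) should persist.

Step 13
Reactants: 12 allyl 3-(benzyloxy)-4-methoxy-2-{[(1Z,3Z)-4-methoxy-3-methyl-2,4-bis(trimethylsilyloxy)buta-1,3-dien-1-yl]oxy}-6-methylbenzoate; 19 (5R)-3-bromo-5-[(1S)-1-phenylethoxy]furan-2(5H)-one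
Product: 22 allyl 3-(benzyloxy)-2-({(3R)-5,7-dihydroxy-6-methyl-1-oxo-3-[(1S)-1-phenylethoxy]-1,3-dihydroisobenzofuran-4-yl}oxy)-4-methoxy-6-methylbenzoate, via bromo cycloadduct 20 (not isolated), via aryl silyl ether 21 (not isolated)
Conditions: 19 (1.2 equiv), 2,6-di-tert-butyl-4-methylpyridine (0.5 equiv), toluene, 25 → 90 °C; then i-Pr2NEt (2 equiv), 25 °C; then pH 7 phosphate buffer–THF
Reagents that add atoms: none
Why: Proposed new method: an α-bromobutenolide has not been shown as the halo-enone partner of a 1-alkoxy-1,3-bis(silyloxy)diene, and the closest known reaction types are the aromatising Diels–Alder or Michael–Dieckmann benzannulations of such dienes with haloquinones and halo-enones and the cycloadditions of 5-alkoxy-2(5H)-furanones. The donor-rich aryloxy-bearing terminus of 12 bonds to the β-carbon (C4) of 19 and the ketene acetal carbon of 12 to the bromine-bearing C3 of 19, in one asynchronous [4+2] event or as a Mukaiyama–Michael addition followed by six-membered closure onto the ester-level carbon, and either way ring B is closed as the carbocycle of cycloadduct 20. This head-to-tail orientation is the selectivity the step needs, and it is secured electronically, since the aryloxy and silyloxy donors polarise the diene toward its aryloxy-bearing terminus and the lactone carbonyl polarises the dienophile toward its β-carbon, with bromine reinforcing the bias as in haloquinones. Adduct 20 loses MeOSiMe3 from its mixed silyl ketal to give a ketone; because bromine and the ring-fusion hydrogen are cis, a simple anti E2 is not available, so the amine is expected to remove the vinylogously acidic proton at the aryloxy-bearing carbon, the extended enolate to ionise the C–Br bond at the carbon flanked by two carbonyls (oxyallyl-type, as in Favorskii ionisations), and loss of the ring-fusion proton to give phenol 21, which is desilylated to 22 on work-up. Both carbons that are sp3 in 20 end up aromatic, so no new stereocentre remains and the facial course of the addition (expected anti to the phenylethoxy group) has no consequence. The acetal carbon takes no part in bond making or breaking and should keep its (R) configuration in the aprotic, buffered medium; the stronger amine is added only after the diene 12 has been consumed, so that any 19 left over, whose C5 hydrogen is vinylogously acidic, can no longer enter the product. The (S)-phenylethyl group turns any epimer at the acetal carbon into a diastereomer that would be visible and removable at this stage.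

Step 14
Reactants: 22 allyl 3-(benzyloxy)-2-({(3R)-5,7-dihydroxy-6-methyl-1-oxo-3-[(1S)-1-phenylethoxy]-1,3-dihydroisobenzofuran-4-yl}oxy)-4-methoxy-6-methylbenzoate
Product: 23 3-(benzyloxy)-2-({(3R)-5,7-dihydroxy-6-methyl-1-oxo-3-[(1S)-1-phenylethoxy]-1,3-dihydroisobenzofuran-4-yl}oxy)-4-methoxy-6-methylbenzoic acid
Conditions: Pd(PPh3)4 (5 mol %), morpholine (5 equiv), THF, rt; citric acid wash
Reagents that add atoms: none
Why: Tsuji–Trost deallylation; zerovalent palladium ionises the allyl ester to a π-allyl complex that the amine captures, under conditions that leave the acetal, the lactone and the benzyl ether alone, and the excess amine keeps the phenols from being allylated.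

Step 15
Reactants: 23 3-(benzyloxy)-2-({(3R)-5,7-dihydroxy-6-methyl-1-oxo-3-[(1S)-1-phenylethoxy]-1,3-dihydroisobenzofuran-4-yl}oxy)-4-methoxy-6-methylbenzoic acid
Product: 24 depsidone carrying the ring A benzyl ether and the (S)-1-phenylethyl acetal of the (R)-lactol
Conditions: DCC (1.3 equiv), DMAP (0.1 equiv), CH2Cl2 (0.005 M), 0 °C → rt
Reagents that add atoms: none
Why: Steglich-type lactonisation; the activated ring A acid can reach only the b2 hydroxyl next to the ether oxygen (7-exo-trig), the b4 hydroxyl being out of reach and hydrogen-bonded to the lactone carbonyl, and high dilution suppresses intermolecular esters.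

Step 16
Reactants: 24 depsidone carrying the ring A benzyl ether and the (S)-1-phenylethyl acetal of the (R)-lactol
Product: 25 CNP0211607.1, the (R)-lactol depsidone
Conditions: H2 (1 atm), 10% Pd/C, EtOAc, rt; filtration through Celite, evaporation below 25 °C
Reagents that add atoms: none
Why: Hydrogenolysis of two benzylic C–O bonds, the aryl benzyl ether and the O–CH(CH3)Ph bond of the acetal; cleavage on the auxiliary side (its phenyl ring adsorbs, the hexasubstituted ring B does not) leaves the lactol C–O bond and hence the (R) configuration untouched, and the neutral aprotic medium should slow ring–chain tautomerism.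

## Compound list

1 | 3,4,5-trimethoxytoluene | Cc1cc(OC)c(OC)c(OC)c1 | starting material
2 | 2,3,4-trimethoxy-6-methylbenzaldehyde | Cc1cc(OC)c(OC)c(OC)c1C=O | intermediate
3 | 2,3-dihydroxy-4-methoxy-6-methylbenzaldehyde | Cc1cc(OC)c(O)c(O)c1C=O | intermediate
4 | 3-(benzyloxy)-2-hydroxy-4-methoxy-6-methylbenzaldehyde | Cc1cc(OC)c(OCc2ccccc2)c(O)c1C=O | intermediate
5 | 3-(benzyloxy)-2-hydroxy-4-methoxy-6-methylbenzoic acid | Cc1cc(OC)c(OCc2ccccc2)c(O)c1C(=O)O | intermediate
6 | allyl 3-(benzyloxy)-2-hydroxy-4-methoxy-6-methylbenzoate | Cc1cc(OC)c(OCc2ccccc2)c(O)c1C(=O)OCC=C | intermediate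
7 | methyl 2-methyl-3-oxobutanoate | COC(=O)C(C)C(C)=O | starting material
8 | methyl 2-bromo-2-methyl-3-oxobutanoate | COC(=O)C(C)(Br)C(C)=O | intermediate (not isolated)
9 | methyl 4-bromo-2-methyl-3-oxobutanoate (racemic) | COC(=O)C(C)C(=O)CBr | intermediate
10 | methyl 4-{2-[(allyloxy)carbonyl]-6-(benzyloxy)-5-methoxy-3-methylphenoxy}-2-methyl-3-oxobutanoate (racemic at C2) | COC(=O)C(C)C(=O)COc1c(OCc2ccccc2)c(OC)cc(C)c1C(=O)OCC=C | intermediate
11 | methyl 4-{2-[(allyloxy)carbonyl]-6-(benzyloxy)-5-methoxy-3-methylphenoxy}-2-methyl-3-(trimethylsilyloxy)but-2-enoate (E/Z mixture) | COC(=O)C(C)=C(O[Si](C)(C)C)COc1c(OCc2ccccc2)c(OC)cc(C)c1C(=O)OCC=C | intermediate (not isolated)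
12 | allyl 3-(benzyloxy)-4-methoxy-2-{[(1Z,3Z)-4-methoxy-3-methyl-2,4-bis(trimethylsilyloxy)buta-1,3-dien-1-yl]oxy}-6-methylbenzoate | CO/C(O[Si](C)(C)C)=C(C)/C(O[Si](C)(C)C)=C/Oc1c(OCc2ccccc2)c(OC)cc(C)c1C(=O)OCC=C | intermediate
13 | furfural | O=Cc1ccco1 | starting material
14 | 5-hydroxyfuran-2(5H)-one (racemic) | OC1OC(=O)C=C1 | intermediate
15 | (S)-1-phenylethanol | C[C@H](O)c1ccccc1 | starting material
16 | 5-[(1S)-1-phenylethoxy]furan-2(5H)-one, both C5 epimers | O=C1C=CC(O[C@@H](C)c2ccccc2)O1 | intermediate
17 | (5R)-5-[(1S)-1-phenylethoxy]furan-2(5H)-one | O=C1C=C[C@H](O[C@@H](C)c2ccccc2)O1 | intermediate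
18 | (5R)-3,4-dibromo-5-[(1S)-1-phenylethoxy]dihydrofuran-2(3H)-one (trans dibromide, C3/C4 not assigned) | BrC1C(Br)[C@H](O[C@@H](C)c2ccccc2)OC1=O | intermediate (not isolated)
19 | (5R)-3-bromo-5-[(1S)-1-phenylethoxy]furan-2(5H)-one | BrC1=C[C@H](O[C@@H](C)c2ccccc2)OC1=O | intermediate
20 | bromo cycloadduct: ring-fused bromo lactone with mixed methyl trimethylsilyl ketal and silyl enol ether (new sp3 centres not assigned) | COC1(O[Si](C)(C)C)C(C)=C(O[Si](C)(C)C)C(Oc4c(OCc5ccccc5)c(OC)cc(C)c4C(=O)OCC=C)C2[C@H](O[C@@H](C)c3ccccc3)OC(=O)C12Br | intermediate (not isolated)
21 | aryl silyl ether: 22 with the b2 hydroxyl as its trimethylsilyl ether | C=CCOC(=O)c1c(C)cc(OC)c(OCc2ccccc2)c1Oc3c(O[Si](C)(C)C)c(C)c(O)c4c3[C@H](O[C@@H](C)c5ccccc5)OC4=O | intermediate (not isolated)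
22 | allyl 3-(benzyloxy)-2-({(3R)-5,7-dihydroxy-6-methyl-1-oxo-3-[(1S)-1-phenylethoxy]-1,3-dihydroisobenzofuran-4-yl}oxy)-4-methoxy-6-methylbenzoate | C=CCOC(=O)c1c(C)cc(OC)c(OCc2ccccc2)c1Oc3c(O)c(C)c(O)c4c3[C@H](O[C@@H](C)c5ccccc5)OC4=O | intermediate
23 | 3-(benzyloxy)-2-({(3R)-5,7-dihydroxy-6-methyl-1-oxo-3-[(1S)-1-phenylethoxy]-1,3-dihydroisobenzofuran-4-yl}oxy)-4-methoxy-6-methylbenzoic acid | OC(=O)c1c(C)cc(OC)c(OCc2ccccc2)c1Oc3c(O)c(C)c(O)c4c3[C@H](O[C@@H](C)c5ccccc5)OC4=O | intermediate
24 | depsidone with ring A benzyl ether and (S)-1-phenylethyl acetal of the (R)-lactol | COc1cc(C)c2c(c1OCc6ccccc6)Oc1c(c(C)c(O)c3c1[C@H](O[C@@H](C)c5ccccc5)OC3=O)OC2=O | intermediate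
25 | CNP0211607.1, (R)-lactol depsidone | COc1cc(C)c2c(c1O)Oc1c(c(C)c(O)c3c1[C@H](O)OC3=O)OC2=O | target

## Step count and risks

Total steps: 16. Longest linear sequence: 11 (steps 1–5, 7, 8, 13–16).

**Step 13 (key step).** The most likely failure is the aromatisation after the two C–C bonds have formed. Because bromine and the ring-fusion hydrogen are cis, loss of HBr depends on the stepwise path described; the carbanion at the aryloxy-bearing carbon may instead displace bromide to close a cyclopropane, or bromine may be lost reductively. Hydrolysis of the diene and steric retardation of the union are secondary risks. The fallback uses known chemistry, sets out from 12 and comes back at 22. Diene 12 is heated in toluene with tert-butyl 4,4-diethoxybut-2-ynoate F1, which is available from 3,3-diethoxyprop-1-yne by lithiation with n-BuLi and trapping with Boc2O. Diels–Alder additions of 1-alkoxy-1,3-bis(silyloxy)dienes to alkynoates are established, have the same electronic regiochemistry (the aryloxy-bearing diene terminus bonds to the acetal-bearing β-carbon) and aromatise directly by loss of MeOSiMe3, with no halide to eliminate. After desilylation this gives allyl 3-(benzyloxy)-2-[3-(tert-butoxycarbonyl)-2-(diethoxymethyl)-4,6-dihydroxy-5-methylphenoxy]-4-methoxy-6-methylbenzoate F2. Brief treatment with CF3CO2H–CH2Cl2–H2O at 0 °C removes the tert-butyl group and the acetal, and the formyl acid closes to the racemic hydroxyphthalide allyl 3-(benzyloxy)-2-[(3,5,7-trihydroxy-6-methyl-1-oxo-1,3-dihydroisobenzofuran-4-yl)oxy]-4-methoxy-6-methylbenzoate F3. Acetalisation of F3 with 15 (PPTS, benzene, water removal) gives 22 and its acetal epimer, the (3S)-epimer of 22 F4; they are diastereomers, so 22 is isolated by chromatography or crystallisation and F4 is re-equilibrated under the same acid. The cost is that the stereocentre is sorted out late, on an advanced intermediate.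

**Step 16.** The most likely failure is erosion of configuration at the lactol carbon once the auxiliary is off, through ring–chain tautomerism during a prolonged reaction or on isolation; over-reduction at the benzylic acetal carbon of ring B is a secondary risk. The fallback sets out from 24 and comes back at 25. The hydrogenolysis is stopped after one equivalent of hydrogen, when the aryl benzyl ether, the more labile of the two groups, should be gone, and the phenol acetal, 24 without its benzyl group F5, is isolated and purified. The last operation is then the cleavage of a single benzylic C–O bond with the shortest possible exposure, followed only by filtration and evaporation. Material of eroded configuration is not lost: re-acetalisation of 25 with 15 (PPTS, benzene, water removal) returns F5 together with its epimer at the acetal carbon, the (S)-acetal epimer of F5 F6; the two are separated, F6 is re-equilibrated, and F5 is hydrogenolysed again.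

**Step 7.** The most likely failure is slow alkylation of the chelated, doubly flanked phenoxide by an electrophile that is itself an enolate, so that self-condensation of 9 takes over. The fallback sets out from 6 and comes back at 10. Phenol 6 is alkylated with methyl bromoacetate (K2CO3, DMF), a small and reliable electrophile, to give allyl 3-(benzyloxy)-4-methoxy-2-(2-methoxy-2-oxoethoxy)-6-methylbenzoate F7. The unhindered methyl ester is saponified with LiOH (1 equiv, THF–H2O, 0 °C) beside the doubly ortho-substituted allyl benzoate, giving {2-[(allyloxy)carbonyl]-6-(benzyloxy)-5-methoxy-3-methylphenoxy}acetic acid F8. Activation with 1,1'-carbonyldiimidazole gives the acyl imidazole of F8 F9, which is C-acylated by the magnesium enolate of the malonate half-ester KO2CCH(CH3)CO2CH3 (MgCl2, Et3N, MeCN) and decarboxylates on work-up to 10.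

**Step 8.** The most likely failure is incomplete second silylation, or hydrolysis of the ketene acetal on isolation, so that the diene is delivered as a mixture with 11. The fallback sets out from 10 and comes back at 12, with 11 isolated on the way. Me3SiCl and Et3N in toluene give 11, which is filtered under argon. Compound 11 is then added at −78 °C to LiN(i-Pr)2 premixed with Me3SiCl in THF (internal quench), so that the dienolate is silylated as it forms, before it can attack the ortho ester or exchange with the ring A methyl. This fallback makes no compound outside the compound list (F0).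

**Step 3.** The most likely failure is poor discrimination between the two phenoxides, with bis-benzylation or alkylation at the chelated oxygen. The fallback sets out from 3 and comes back at 4. Both hydroxyls are benzylated (BnBr, K2CO3, DMF) to give 2,3-bis(benzyloxy)-4-methoxy-6-methylbenzaldehyde F10. MgBr2·OEt2 in toluene–Et2O then removes only the benzyl group ortho to the aldehyde, by chelation between the carbonyl and the ether oxygen, and gives 4.

## Further compounds

F1 | step 13 | tert-butyl 4,4-diethoxybut-2-ynoate | CCOC(OCC)C#CC(=O)OC(C)(C)C
F2 | step 13 | allyl 3-(benzyloxy)-2-[3-(tert-butoxycarbonyl)-2-(diethoxymethyl)-4,6-dihydroxy-5-methylphenoxy]-4-methoxy-6-methylbenzoate | C=CCOC(=O)c1c(C)cc(OC)c(OCc2ccccc2)c1Oc1c(O)c(C)c(O)c(C(=O)OC(C)(C)C)c1C(OCC)OCC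
F3 | step 13 | allyl 3-(benzyloxy)-2-[(3,5,7-trihydroxy-6-methyl-1-oxo-1,3-dihydroisobenzofuran-4-yl)oxy]-4-methoxy-6-methylbenzoate (racemic) | C=CCOC(=O)c1c(C)cc(OC)c(OCc2ccccc2)c1Oc1c(O)c(C)c(O)c2c1C(O)OC2=O
F4 | step 13 | (3S)-epimer of 22 | C=CCOC(=O)c1c(C)cc(OC)c(OCc2ccccc2)c1Oc3c(O)c(C)c(O)c4c3[C@@H](O[C@@H](C)c5ccccc5)OC4=O
F5 | step 16 | 24 without its benzyl group (free ring A phenol, (S)-1-phenylethyl acetal of the (R)-lactol) | COc1cc(C)c2c(c1O)Oc1c(c(C)c(O)c3c1[C@H](O[C@@H](C)c4ccccc4)OC3=O)OC2=O
F6 | step 16 | (S)-acetal epimer of F5 | COc1cc(C)c2c(c1O)Oc1c(c(C)c(O)c3c1[C@@H](O[C@@H](C)c4ccccc4)OC3=O)OC2=O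
F7 | step 7 | allyl 3-(benzyloxy)-4-methoxy-2-(2-methoxy-2-oxoethoxy)-6-methylbenzoate | COC(=O)COc1c(OCc2ccccc2)c(OC)cc(C)c1C(=O)OCC=C
F8 | step 7 | {2-[(allyloxy)carbonyl]-6-(benzyloxy)-5-methoxy-3-methylphenoxy}acetic acid | OC(=O)COc1c(OCc2ccccc2)c(OC)cc(C)c1C(=O)OCC=C
F9 | step 7 | acyl imidazole of F8 | O=C(COc1c(OCc2ccccc2)c(OC)cc(C)c1C(=O)OCC=C)n1ccnc1
F0 | step 8 | none | none
F10 | step 3 | 2,3-bis(benzyloxy)-4-methoxy-6-methylbenzaldehyde | Cc1cc(OC)c(OCc2ccccc2)c(OCc2ccccc2)c1C=O
A1 | alternative 1 | bis-benzyl-protected lactol depsidone (racemic, R drawn) | COc1cc(C)c2c(c1OCc4ccccc4)Oc3c(c(C)c(OCc5ccccc5)c6c3[C@H](O)OC6=O)OC2=O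
A2 | alternative 1 | bis-benzyl-protected depsidone with Br at b5 and CHO at b6 | COc1cc(C)c2c(c1OCc4ccccc4)Oc3c(c(C)c(OCc5ccccc5)c(Br)c3C=O)OC2=O
A3 | alternative 2 | depsidone with free ring A hydroxyl, ring B benzyl ether, allyl ester and aldehyde | COc1cc(C)c2c(c1O)Oc3c(c(C)c(OCc4ccccc4)c(C(=O)OCC=C)c3C=O)OC2=O
A4 | alternative 2 | depside: 5-hydroxy-4-methoxy-2-methylbenzoate of the ring B phenol | COc1cc(C)c(cc1O)C(=O)Oc2c(C)c(OCc3ccccc3)c(C(=O)OCC=C)c(C=O)c2O
A5 | alternative 3 | tert-butyl 3-(benzyloxy)-2-(dimethoxymethyl)-4,6-dihydroxy-5-methylbenzoate | COC(OC)c1c(OCc2ccccc2)c(O)c(C)c(O)c1C(=O)OC(C)(C)C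
A6 | alternative 3 | tert-butyl 6-(benzyloxy)-8,8-dimethoxy-4-methyl-3,5,7-trioxooctanoate | COC(OC)C(=O)C(OCc1ccccc1)C(=O)C(C)C(=O)CC(=O)OC(C)(C)C
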